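Ring B is not brought in as an arene. It is grown on chroman C3 from two open-chain partners. The feature used is its substitution pattern: C1' alkyl, C2' OH, C3' prenyl, C4' O, and bare C5'/C6'. This is the print left by a β-substituted vinylketene (C2', C5', C6', C1') and a prenylated silyl ynol ether (C3', C4'). One light-then-heat cascade forges four C–C bonds, closes the ring and places every substituent. The C3 stereocenter, set earlier by asymmetric hydrogenation of a 2H-chromene-3-carboxylic acid, stays a spectator. The precursor is an (S,E)-vinyl diazomethyl ketone on C3 of the 8-prenyl-7-silyloxychroman.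

Key step: step 11

Assumption: the SMILES is read as the (3S)-isoflavan; the (S)-ligand in step 5 is chosen by analogy with tiglic and (E)-2-alkylcinnamic acids, and the (R)-ligand would be used if a trial run showed the opposite sense.

Step 1
Reactants: 1 2,4-dihydroxybenzaldehyde; 2 prenyl bromide (1-bromo-3-methylbut-2-ene)
Product: 3 2,4-dihydroxy-3-(3-methylbut-2-enyl)benzaldehyde
Conditions: KOH (1.1 equiv), H2O, 0 °C to rt; chromatography
Reagents that add atoms: none
Why: Base-mediated C-prenylation of an ambident resorcinolate: in water the oxygens are solvated, so the soft allylic bromide should be taken up at C3, the carbon activated by both oxygens, and the O-prenyl and C5 isomers that accompany it are removed at this cheap first stage.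

Step 2
Reactants: 3 2,4-dihydroxy-3-(3-methylbut-2-enyl)benzaldehyde
Product: 4 2-hydroxy-3-(3-methylbut-2-enyl)-4-(triisopropylsilyloxy)benzaldehyde
Conditions: TIPSCl (1.05 equiv), imidazole (2 equiv), CH2Cl2, 0 °C to rt
Reagents that add atoms: triisopropylsilyl chloride, CC(C)[Si](Cl)(C(C)C)C(C)C
Why: Chemoselective O-silylation: the C2 hydroxyl is locked in a hydrogen bond to the formyl oxygen and is flanked on both sides, so the bulky chlorosilane should take only the more acidic, free C4 hydroxyl.

Step 3
Reactants: 4 2-hydroxy-3-(3-methylbut-2-enyl)-4-(triisopropylsilyloxy)benzaldehyde; 5 acrolein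
Product: 6 8-(3-methylbut-2-enyl)-7-(triisopropylsilyloxy)-2H-chromene-3-carbaldehyde
Conditions: 5 (1.5 equiv), DABCO (0.5 equiv), CHCl3–H2O, rt
Reagents that add atoms: none
Why: Domino oxa-Michael addition/intramolecular aldol condensation of a salicylaldehyde with an enal, the standard entry to 2H-chromene-3-carbaldehydes, closes the pyran ring (O1–C2 and C3–C4), and an amine base at room temperature is chosen to spare the aryl silyl ether para to the formyl group.

Step 4
Reactants: 6 8-(3-methylbut-2-enyl)-7-(triisopropylsilyloxy)-2H-chromene-3-carbaldehyde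
Product: 7 8-(3-methylbut-2-enyl)-7-(triisopropylsilyloxy)-2H-chromene-3-carboxylic acid
Conditions: NaClO2, NaH2PO4, 2-methylbut-2-ene (20 equiv), t-BuOH–H2O, 0 °C to rt
Reagents that add atoms: sodium chlorite, [Na+].[O-]Cl=O
Why: Pinnick oxidation takes the enal to the acid at buffered pH, the large excess of 2-methylbut-2-ene intercepts HOCl before it can reach the prenyl group or the electron-rich ring, and no ester has to be cleaved by acid (a danger for the prenyl group) or by hydroxide (a danger for the silyl ether).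

Step 5
Reactants: 7 8-(3-methylbut-2-enyl)-7-(triisopropylsilyloxy)-2H-chromene-3-carboxylic acid
Product: 8 (R)-8-(3-methylbut-2-enyl)-7-(triisopropylsilyloxy)chroman-3-carboxylic acid
Conditions: Ru(OAc)2[(S)-H8-BINAP] (1 mol %), H2 (50 bar), MeOH, 25 °C
Reagents that add atoms: none
Why: Noyori-type carboxylate-directed asymmetric hydrogenation of a cyclic (E)-α-substituted cinnamic acid: the substrate binds to divalent ruthenium through its carboxylate, the chiral diphosphine selects the face of C3=C4 that receives hydrogen and so sets C3 as (R) (the same spatial arrangement as (3S) in the target, because CO2H outranks C2), and the prenyl alkene, which cannot chelate, should stay untouched.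

Step 6
Reactants: 8 (R)-8-(3-methylbut-2-enyl)-7-(triisopropylsilyloxy)chroman-3-carboxylic acid
Product: 10 (R)-N-methoxy-N-methyl-8-(3-methylbut-2-enyl)-7-(triisopropylsilyloxy)chroman-3-carboxamide, via acyl imidazolide 9 (not isolated)
Conditions: 1,1'-carbonyldiimidazole (1.1 equiv), CH2Cl2, 0 °C to rt; then MeNH(OMe)·HCl (1.3 equiv), rt
Reagents that add atoms: 1,1'-carbonyldiimidazole, O=C(n1ccnc1)n1ccnc1 (imidazolyl group of 9 only); N,O-dimethylhydroxylamine hydrochloride, CNOC.Cl
Why: Weinreb amide formation by acyl transfer through the acyl imidazolide; imidazole is the strongest base present, so neither enolisation at C3 nor β-elimination of the ring oxygen O1 is expected.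

Step 7
Reactants: 10 (R)-N-methoxy-N-methyl-8-(3-methylbut-2-enyl)-7-(triisopropylsilyloxy)chroman-3-carboxamide
Product: 11 (R)-8-(3-methylbut-2-enyl)-7-(triisopropylsilyloxy)chroman-3-carbaldehyde
Conditions: i-Bu2AlH (1.2 equiv), THF, −78 °C; aq. potassium sodium tartrate
Reagents that add atoms: none
Why: Weinreb amide reduction: the chelated tetrahedral aluminium adduct holds the aldehyde oxidation level until the cold, near-neutral work-up, and the aldehyde is used crude at once because its α-carbon C3 can epimerise.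

Step 8
Reactants: 11 (R)-8-(3-methylbut-2-enyl)-7-(triisopropylsilyloxy)chroman-3-carbaldehyde; 12 1-(triphenylphosphoranylidene)propan-2-one
Product: 13 (S,E)-4-[8-(3-methylbut-2-enyl)-7-(triisopropylsilyloxy)chroman-3-yl]but-3-en-2-one
Conditions: 12 (1.3 equiv), CH2Cl2, rt to 40 °C
Reagents that add atoms: none
Why: Wittig olefination with a stabilised ylide is (E)-selective and needs no added base, which protects the α-stereocenter of 11 from epimerisation and from retro-oxa-Michael ring opening, and after this step C3 is only allylic.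

Step 9
Reactants: 13 (S,E)-4-[8-(3-methylbut-2-enyl)-7-(triisopropylsilyloxy)chroman-3-yl]but-3-en-2-one
Product: 15 (S,E)-1-diazo-4-[8-(3-methylbut-2-enyl)-7-(triisopropylsilyloxy)chroman-3-yl]but-3-en-2-one, via trifluoroacetyl diketone 14 (not isolated)
Conditions: LiN(SiMe3)2 (1.1 equiv), THF, −78 °C; CF3CO2CH2CF3 (1.2 equiv), −78 °C; cold 5% aq. HCl; then 4-acetamidobenzenesulfonyl azide (1.5 equiv), Et3N (1.5 equiv), H2O (1 equiv), MeCN, rt
Reagents that add atoms: 2,2,2-trifluoroethyl trifluoroacetate, O=C(OCC(F)(F)F)C(F)(F)F (trifluoroacetyl group of 14 only); 4-acetamidobenzenesulfonyl azide, CC(=O)Nc1ccc(cc1)S(=O)(=O)N=[N+]=[N-]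
Why: Detrifluoroacetylative (Regitz-type) diazo transfer: kinetic deprotonation at −78 °C takes the methyl group and not the γ-hydrogen at C3, trifluoroacetylation activates that carbon, and the sulfonyl azide then delivers N2 while the trifluoroacetyl group leaves as the N-sulfonyl amide, a route that avoids diazomethane, which would add to the enone as a dipole.

Step 10
Reactants: 16 ethyl 4-methylpent-3-enoate
Product: 19 5-methyl-1-(triisopropylsilyloxy)hex-4-en-1-yne, via dibromo enolate 17 (not isolated), via lithium ynolate 18 (not isolated)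
Conditions: CH2Br2, lithium 2,2,6,6-tetramethylpiperidide, THF, −78 °C; 16; LiN(SiMe3)2, then n-BuLi, −78 °C to rt; TIPSCl, −78 °C to rt
Reagents that add atoms: dibromomethane, BrCBr; triisopropylsilyl chloride, CC(C)[Si](Cl)(C(C)C)C(C)C (the lithium of 17 and 18 comes from the lithium bases)
Why: Kowalski ester homologation stopped at the ynolate stage: LiCHBr2 adds to the ester, dibromo enolate 17 undergoes Br/Li exchange and a 1,2-shift of the prenyl group with loss of LiBr to give ynolate 18, and the bulky chlorosilane traps it on oxygen and not on carbon.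

Step 11
Reactants: 15 (S,E)-1-diazo-4-[8-(3-methylbut-2-enyl)-7-(triisopropylsilyloxy)chroman-3-yl]but-3-en-2-one; 19 5-methyl-1-(triisopropylsilyloxy)hex-4-en-1-yne
Product: 24 (S)-2-(3-methylbut-2-enyl)-6-[8-(3-methylbut-2-enyl)-7-(triisopropylsilyloxy)chroman-3-yl]-3-(triisopropylsilyloxy)phenol (the 7,4'-bis-TIPS ether of the target), via vinylketene 20 (not isolated), via alkenylcyclobutenone 21 (not isolated), via dienylketene 22 (not isolated), via cyclohexadienone 23 (not isolated)
Conditions: 19 (2 equiv), degassed ClCH2CH2Cl, hν (254 nm, low-pressure mercury lamps, Vycor), rt; then 80 °C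
Reagents that add atoms: none
Why: Danheiser benzannulation in its diazo ketone form: light expels N2 from 15 and the alkenyl group shifts (photochemical Wolff rearrangement, making C5'–C6') to give vinylketene 20, whose ketene C=C adds to ynol ether 19 in a (2+2) cycloaddition (C2'–C3' and C4'–C5') to give the 4-alkenylcyclobut-2-enone 21. Light or the final heating opens 21 by a 4π electrocyclic reaction to dienylketene 22, which closes ring B, the only ring formed, by 6π electrocyclisation (C1'–C2') to dienone 23, and tautomerisation gives the free C2' phenol. The closest known reaction type is this same annulation of α'-diazo enones with trialkylsilyloxyalkynes to resorcinol monosilyl ethers. No lasting stereocenter is created: the sp3 carbons of 21 and 23 are transient and are erased, and chroman C3 never joins the reacting π system, so its (S) configuration should pass through these neutral conditions unchanged. The selectivity needed is regiochemical: oxygen donation makes the prenyl-bearing alkyne carbon the nucleophilic end, so it bonds to the electrophilic ketene carbonyl carbon, which places prenyl at C3' between the two oxygens and the silyloxy group at C4'. The excess of 19 should outrun ketene dimerisation and acylation of the product phenol, and the isolated prenyl alkenes are far poorer ketenophiles than the ynol ether.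

Step 12
Reactants: 24 the 7,4'-bis-TIPS ether of the target
Product: 25 (3S)-7,2',4'-trihydroxy-8,3'-diprenylisoflavan, 4-[(3S)-7-hydroxy-8-(3-methylbut-2-enyl)chroman-3-yl]-2-(3-methylbut-2-enyl)benzene-1,3-diol (target)
Conditions: Bu4NF (2.5 equiv), AcOH (2.5 equiv), THF, 0 °C to rt
Reagents that add atoms: none
Why: Fluoride-induced cleavage of both aryl silyl ethers is driven by the Si–F bond, buffering with acetic acid keeps the electron-rich phenolates from air oxidation, and the absence of strong acid prevents cyclisation of the ortho-prenylphenols to dimethylchromans.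

Compound list
1 | 2,4-dihydroxybenzaldehyde | O=Cc1ccc(O)cc1O | starting material
2 | prenyl bromide (1-bromo-3-methylbut-2-ene) | CC(C)=CCBr | starting material
3 | 2,4-dihydroxy-3-(3-methylbut-2-enyl)benzaldehyde | O=Cc1ccc(O)c(CC=C(C)C)c1O | intermediate
4 | 2-hydroxy-3-(3-methylbut-2-enyl)-4-(triisopropylsilyloxy)benzaldehyde | O=Cc1ccc(O[Si](C(C)C)(C(C)C)C(C)C)c(CC=C(C)C)c1O | intermediate
5 | acrolein | C=CC=O | starting material
6 | 8-(3-methylbut-2-enyl)-7-(triisopropylsilyloxy)-2H-chromene-3-carbaldehyde | O=CC1=Cc2ccc(O[Si](C(C)C)(C(C)C)C(C)C)c(CC=C(C)C)c2OC1 | intermediate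
7 | 8-(3-methylbut-2-enyl)-7-(triisopropylsilyloxy)-2H-chromene-3-carboxylic acid | O=C(O)C1=Cc2ccc(O[Si](C(C)C)(C(C)C)C(C)C)c(CC=C(C)C)c2OC1 | intermediate
8 | (R)-8-(3-methylbut-2-enyl)-7-(triisopropylsilyloxy)chroman-3-carboxylic acid | O=C(O)[C@H]1COc2c(ccc(O[Si](C(C)C)(C(C)C)C(C)C)c2CC=C(C)C)C1 | intermediate
9 | (R)-(imidazol-1-yl)[8-(3-methylbut-2-enyl)-7-(triisopropylsilyloxy)chroman-3-yl]methanone (acyl imidazolide, not isolated) | O=C(n1ccnc1)[C@H]1COc2c(ccc(O[Si](C(C)C)(C(C)C)C(C)C)c2CC=C(C)C)C1 | intermediate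
10 | (R)-N-methoxy-N-methyl-8-(3-methylbut-2-enyl)-7-(triisopropylsilyloxy)chroman-3-carboxamide | CON(C)C(=O)[C@H]1COc2c(ccc(O[Si](C(C)C)(C(C)C)C(C)C)c2CC=C(C)C)C1 | intermediate
11 | (R)-8-(3-methylbut-2-enyl)-7-(triisopropylsilyloxy)chroman-3-carbaldehyde | O=C[C@H]1COc2c(ccc(O[Si](C(C)C)(C(C)C)C(C)C)c2CC=C(C)C)C1 | intermediate
12 | 1-(triphenylphosphoranylidene)propan-2-one | CC(=O)C=P(c1ccccc1)(c1ccccc1)c1ccccc1 | starting material
13 | (S,E)-4-[8-(3-methylbut-2-enyl)-7-(triisopropylsilyloxy)chroman-3-yl]but-3-en-2-one | CC(=O)/C=C/[C@H]1COc2c(ccc(O[Si](C(C)C)(C(C)C)C(C)C)c2CC=C(C)C)C1 | intermediate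
14 | (S,E)-1,1,1-trifluoro-6-[8-(3-methylbut-2-enyl)-7-(triisopropylsilyloxy)chroman-3-yl]hex-5-ene-2,4-dione (not isolated) | O=C(CC(=O)C(F)(F)F)/C=C/[C@H]1COc2c(ccc(O[Si](C(C)C)(C(C)C)C(C)C)c2CC=C(C)C)C1 | intermediate
15 | (S,E)-1-diazo-4-[8-(3-methylbut-2-enyl)-7-(triisopropylsilyloxy)chroman-3-yl]but-3-en-2-one | O=C(C=[N+]=[N-])/C=C/[C@H]1COc2c(ccc(O[Si](C(C)C)(C(C)C)C(C)C)c2CC=C(C)C)C1 | intermediate
16 | ethyl 4-methylpent-3-enoate | CCOC(=O)CC=C(C)C | starting material
17 | lithium enolate of 1,1-dibromo-5-methylhex-4-en-2-one (not isolated) | [Li+].[O-]C(CC=C(C)C)=C(Br)Br | intermediate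
18 | lithium 5-methylhex-4-en-1-yn-1-olate (ynolate, not isolated) | [Li+].[O-]C#CCC=C(C)C | intermediate
19 | 5-methyl-1-(triisopropylsilyloxy)hex-4-en-1-yne | CC(C)=CCC#CO[Si](C(C)C)(C(C)C)C(C)C | intermediate
20 | (S,E)-4-[8-(3-methylbut-2-enyl)-7-(triisopropylsilyloxy)chroman-3-yl]buta-1,3-dien-1-one (vinylketene, not isolated) | O=C=C/C=C/[C@H]1COc2c(ccc(O[Si](C(C)C)(C(C)C)C(C)C)c2CC=C(C)C)C1 | intermediate
21 | 4-{(E)-2-[(S)-8-(3-methylbut-2-enyl)-7-(triisopropylsilyloxy)chroman-3-yl]vinyl}-2-(3-methylbut-2-enyl)-3-(triisopropylsilyloxy)cyclobut-2-en-1-one (both C4 epimers, not isolated) | O=C1C(CC=C(C)C)=C(O[Si](C(C)C)(C(C)C)C(C)C)C1/C=C/[C@H]2COc3c(ccc(O[Si](C(C)C)(C(C)C)C(C)C)c3CC=C(C)C)C2 | intermediate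
22 | (3E,5E)-6-[(S)-8-(3-methylbut-2-enyl)-7-(triisopropylsilyloxy)chroman-3-yl]-2-(3-methylbut-2-enyl)-3-(triisopropylsilyloxy)hexa-1,3,5-trien-1-one (dienylketene, ketene and vinyl cis on C3=C4, not isolated) | O=C=C(CC=C(C)C)/C(O[Si](C(C)C)(C(C)C)C(C)C)=C\C=C\[C@H]2COc3c(ccc(O[Si](C(C)C)(C(C)C)C(C)C)c3CC=C(C)C)C2 | intermediate
23 | 6-[(S)-8-(3-methylbut-2-enyl)-7-(triisopropylsilyloxy)chroman-3-yl]-2-(3-methylbut-2-enyl)-3-(triisopropylsilyloxy)cyclohexa-2,4-dien-1-one (both C6 epimers, not isolated) | O=C1C(CC=C(C)C)=C(O[Si](C(C)C)(C(C)C)C(C)C)C=CC1[C@H]2COc3c(ccc(O[Si](C(C)C)(C(C)C)C(C)C)c3CC=C(C)C)C2 | intermediate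
24 | (S)-2-(3-methylbut-2-enyl)-6-[8-(3-methylbut-2-enyl)-7-(triisopropylsilyloxy)chroman-3-yl]-3-(triisopropylsilyloxy)phenol | CC(C)=CCc1c(O[Si](C(C)C)(C(C)C)C(C)C)ccc([C@H]2COc3c(ccc(O[Si](C(C)C)(C(C)C)C(C)C)c3CC=C(C)C)C2)c1O | intermediate
25 | 4-[(3S)-7-hydroxy-8-(3-methylbut-2-enyl)chroman-3-yl]-2-(3-methylbut-2-enyl)benzene-1,3-diol | CC(C)=CCc1c(O)ccc([C@H]2COc3c(ccc(O)c3CC=C(C)C)C2)c1O | target

Total step count: 12. Longest linear sequence: 11 (steps 1 to 9, 11 and 12); step 10 is a one-step branch.

Steps most likely to fail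

Step 11.
- **What may go wrong:** The enone may isomerise from E to Z before nitrogen is lost. Ring A and the growing phenol may filter the light. The short-lived monosubstituted ketene may dimerise or acylate the product phenol faster than the alkyne captures it.
- **Fallback (sets out from 15 and 19, comes back at 24):** The transient ketene is replaced by an isolable one, and the (2+2)/4π sequence by a polar addition. C-Silylation of 15 (TIPSOTf, i-Pr2NEt, Et2O–hexane, 0 °C to rt) gives the α-silyl diazo ketone F1. Its Wolff rearrangement (hν 300 nm, benzene) gives the (triisopropylsilyl)vinylketene F2, which silicon stabilises enough for chromatography. Separately, 19 is cleaved with MeLi (THF, 0 °C to rt) back to clean ynolate 18. The prenyl-bearing carbon of 18 attacks the ketene carbonyl of F2 (THF, −78 °C to rt) to give the lithium 3-oxidodienylketene F3, which closes by 6π electrocyclisation. Aromatisation and the carbon-to-oxygen silyl shift from C5' to O4' that is typical of this ynolate annulation should give 24 on aqueous work-up. In this variant the C2' hydroxyl stems from the ynolate and O4' from the ketene, but the substitution pattern is the same.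

Step 5.
- **What may go wrong:** Facial selectivity may be poor on this cyclic acid, whose α-substituent is an aryloxymethyl group and not a plain alkyl group.
- **Fallback (sets out from 7, comes back at 8):** Catalytic enantioselection is exchanged for separation of covalent diastereomers. Hydrogenation of 7 with Ru(OAc)2[rac-BINAP] (H2, MeOH) gives the racemic chroman acid F4. Coupling with (S)-4-benzyloxazolidin-2-one (dicyclohexylcarbodiimide, DMAP, CH2Cl2) gives the (R)-acyl imide F5 and the (S)-acyl imide F6, which are separated on silica gel or by crystallisation. LiOH/H2O2 (THF–H2O, 0 °C) cleaves F5 to 8 and returns the auxiliary.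

Step 10.
- **What may go wrong:** The lithium bases may deprotonate the doubly activated C2 methylene of the β,γ-unsaturated ester instead of allowing carbonyl addition, with drift of the alkene into conjugation.
- **Fallback (sets out from 2, comes back at 18):** The ynolate oxygen is introduced by oxidation of an acetylide and not by rearrangement of an ester. Coupling of 2 with HC≡CMgBr (CuBr·SMe2, 5 mol %, THF, 0 °C) gives 5-methylhex-4-en-1-yne F7. n-BuLi (THF, −78 °C) gives the lithium acetylide F8. LiOOt-Bu (from t-BuOOH and LiN(SiMe3)2, −78 to 0 °C) oxidises F8 to ynolate 18, which is silylated on oxygen (TIPSOTf, −78 °C) to 19.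

Further compounds
F1 | step 11 | (S,E)-1-diazo-4-[8-(3-methylbut-2-enyl)-7-(triisopropylsilyloxy)chroman-3-yl]-1-(triisopropylsilyl)but-3-en-2-one | O=C(C(=[N+]=[N-])[Si](C(C)C)(C(C)C)C(C)C)/C=C/[C@H]1COc2c(ccc(O[Si](C(C)C)(C(C)C)C(C)C)c2CC=C(C)C)C1
F2 | step 11 | (S,E)-4-[8-(3-methylbut-2-enyl)-7-(triisopropylsilyloxy)chroman-3-yl]-2-(triisopropylsilyl)buta-1,3-dien-1-one | O=C=C([Si](C(C)C)(C(C)C)C(C)C)/C=C/[C@H]1COc2c(ccc(O[Si](C(C)C)(C(C)C)C(C)C)c2CC=C(C)C)C1
F3 | step 11 | lithium 3-oxidodienylketene from 18 and F2 | [Li+].[O-]C(C(CC=C(C)C)=C=O)=C([Si](C(C)C)(C(C)C)C(C)C)/C=C/[C@H]1COc2c(ccc(O[Si](C(C)C)(C(C)C)C(C)C)c2CC=C(C)C)C1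
F4 | step 5 | rac-8-(3-methylbut-2-enyl)-7-(triisopropylsilyloxy)chroman-3-carboxylic acid | O=C(O)C1COc2c(ccc(O[Si](C(C)C)(C(C)C)C(C)C)c2CC=C(C)C)C1
F5 | step 5 | (S)-4-benzyl-3-[(R)-8-(3-methylbut-2-enyl)-7-(triisopropylsilyloxy)chroman-3-carbonyl]oxazolidin-2-one | O=C1OC[C@H](Cc2ccccc2)N1C(=O)[C@H]3COc4c(ccc(O[Si](C(C)C)(C(C)C)C(C)C)c4CC=C(C)C)C3
F6 | step 5 | (S)-4-benzyl-3-[(S)-8-(3-methylbut-2-enyl)-7-(triisopropylsilyloxy)chroman-3-carbonyl]oxazolidin-2-one | O=C1OC[C@H](Cc2ccccc2)N1C(=O)[C@@H]3COc4c(ccc(O[Si](C(C)C)(C(C)C)C(C)C)c4CC=C(C)C)C3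
F7 | step 10 | 5-methylhex-4-en-1-yne | C#CCC=C(C)C
F8 | step 10 | lithium 5-methylhex-4-en-1-yn-1-ide | [Li]C#CCC=C(C)C
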